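Squalene numbering is used: oxepane A (O, C2–C7), cyclohexane B (C6–C11), bridge C12–C13, cyclohexane C (C14–C19), oxepane D (C18–C23, O). The halves differ only at C10 (axial acetate) and C15 (equatorial acetate), so the cut is unsymmetrical, at C11–C12. C11 lies alpha to C10, a latent ketone. A Horner–Wadsworth–Emmons union joins an acyclic thirteen-carbon diepoxy beta-keto phosphonate (rings A and B still unfolded) to the finished seventeen-carbon ring C/D aldehyde. It forges C11=C12 and leaves an enone, which later delivers the C10=C11 enol silane regiospecifically. That nucleophile ends a diepoxide cascade closing A and B. Methyllithium then attacks C10 equatorially.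

Key step: step 8

Remark: all names use the numbering above. The configuration at C3 and C22 of the intermediates is of no consequence, since both carbons end as ketones. The L-fructose-derived epoxidation ketone is treated as a purchased catalyst.

Step 1
Reactants: 1 (E)-geranylacetone
Product: 2 (3S,6S,7S)-diepoxy ketone
Conditions: L-fructose-derived Shi ketone (1,2:4,5-di-O-isopropylidene-beta-L-erythro-2,3-hexodiulo-2,6-pyranose, 0.3 equiv), Oxone, K2CO3, Bu4NHSO4, Na2B4O7/Na2EDTA buffer (pH 10.5), MeCN–CH2(OMe)2–H2O, 0 °C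
Reagents that add atoms: potassium peroxymonosulfate (Oxone) [K+].[O-]S(=O)(=O)OO
Why: Shi asymmetric epoxidation, in which the chiral dioxirane transfers oxygen through a spiro transition state to the same face of both trisubstituted alkenes and so sets C3, C6 and C7 as S by catalyst control, while the saturated methyl ketone is inert at this pH.

Step 2
Reactants: 2 (3S,6S,7S)-diepoxy ketone
Product: 4 diethyl diepoxy beta-keto phosphonate, via beta-keto phosphonite 3 (not isolated)
Conditions: LDA, THF, −78 °C; ClP(OEt)2, −78 °C → rt; then 30% aq. H2O2, 0 °C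
Reagents that add atoms: diethyl chlorophosphite CCOP(Cl)OCC; hydrogen peroxide OO
Why: Kinetic deprotonation of the methyl ketone at C11, C–P bond formation between the enolate and the trivalent phosphorus chloride, and oxidation of the phosphonite (enolate phosphonylation route to beta-keto phosphonates) place the activating group on C11 only, and the trisubstituted epoxides survive LDA at −78 °C.

Step 3
Reactants: 5 (2E,6E)-farnesyl acetate
Product: 6 (18S,19S,22S)-diepoxyfarnesyl acetate
Conditions: L-fructose-derived Shi ketone (0.3 equiv), Oxone (controlled amount), K2CO3, Bu4NHSO4, Na2B4O7/Na2EDTA buffer (pH 10.5), MeCN–CH2(OMe)2–H2O, 0 °C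
Reagents that add atoms: potassium peroxymonosulfate (Oxone) [K+].[O-]S(=O)(=O)OO
Why: Shi asymmetric epoxidation that is regioselective because the allylic acetate deactivates the C14=C15 alkene inductively, so only the two distal trisubstituted alkenes react and C18, C19 and C22 are set as S by the catalyst.

Step 4
Reactants: 6 (18S,19S,22S)-diepoxyfarnesyl acetate
Product: 7 methyl (14E)-diepoxyhomofarnesoate
Conditions: Pd2(dba)3·CHCl3 (cat.), PPh3, NaBr (cat.), iPr2NEt, MeOH, CO (30 atm), 50 °C
Reagents that add atoms: carbon monoxide [C-]#[O+]; methanol CO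
Why: Palladium-catalysed alkoxycarbonylation of an allylic acetate, in which bromide-assisted ionisation by zerovalent palladium gives the pi-allyl complex, CO inserts at the unsubstituted terminus (new carbon C12) and methanolysis releases the linear beta,gamma-unsaturated ester with the E alkene retained, isolated trisubstituted epoxides being inert to the catalyst.

Step 5
Reactants: 7 methyl (14E)-diepoxyhomofarnesoate
Product: 9 tricyclic silyloxy lactone, via O-methyl lactonium triflate 8 (not isolated)
Conditions: TBSOTf (1.2 equiv), 2,6-di-tert-butyl-4-methylpyridine, CH2Cl2, −78 °C; then Et3N, −78 °C → rt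
Reagents that add atoms: tert-butyldimethylsilyl triflate CC(C)(C)[Si](C)(C)OS(=O)(=O)C(F)(F)F
Why: Silyl-triflate-promoted tandem oxa- and carbacyclisation (epoxide-opening cascade merged with a cation–olefin cyclisation), in which O-silylation of the terminal epoxide, attack of the C18–C19 epoxide oxygen on C23 (oxepane D), anti opening of the epoxonium at C19 by the E C14=C15 alkene through a chair (ring C, trans fusion, axial H14) and anti capture of the C15 cation by the ester carbonyl give the trans-fused lactonium ion, so that C14 and C15 (equatorial oxygen) follow from the alkene geometry and C18/C19 from the epoxide, before triethylamine removes the O-methyl group.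

Step 6
Reactants: 9 tricyclic silyloxy lactone
Product: 11 C15 trimethylsilyl ether Weinreb amide, via hydroxy amide 10 (not isolated)
Conditions: MeNH(OMe)·HCl, iPrMgCl, THF, −20 → 0 °C; then TMSCl, imidazole, 0 °C → rt
Reagents that add atoms: N,O-dimethylhydroxylamine hydrochloride CNOC.Cl; chlorotrimethylsilane C[Si](C)(C)Cl
Why: Aminolysis of the lactone by the chloromagnesium amide (Weinreb amide formation) frees the C15 alkoxide, which is silylated in the same flask before it can relactonise, and no stereocentre is touched.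

Step 7
Reactants: 11 C15 trimethylsilyl ether Weinreb amide
Product: 12 ring C/D aldehyde
Conditions: iBu2AlH, CH2Cl2, −78 °C; aq. potassium sodium tartrate
Reagents that add atoms: none
Why: Partial reduction of a Weinreb amide, whose chelated tetrahedral aluminium adduct holds until work-up and so stops at the C12 aldehyde, which cannot close to a lactol because O15 is silylated.

Step 8
Reactants: 4 diethyl diepoxy beta-keto phosphonate; 12 ring C/D aldehyde
Product: 13 (11E)-diepoxy enone
Conditions: LiCl, iPr2NEt, MeCN–THF, rt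
Reagents that add atoms: none
Why: Lithium-assisted deprotonation of the beta-keto phosphonate at C11, addition of the stabilised carbanion to the C12 aldehyde and syn loss of diethyl phosphate from the oxaphosphetane create the C11=C12 bond, which is a Horner–Wadsworth–Emmons olefination under Masamune–Roush conditions, a standard late fragment union. The step closes no ring and creates no stereocentre, and its only stereochemical output is the E alkene, favoured by reversible addition of the stabilised anion. It exploits that C11 sits alpha to C10, the ring B carbon that carries the axial acetate and is therefore a ketone in disguise, and that before ring B exists C11 is an unhindered carbon rather than a neopentyl ring position next to quaternary C6. The selectivity needed is chemoselectivity: the amine base is too weak to enolise aldehyde 12, to open the epoxides or to cleave the silyl ethers, and the phosphonate makes C11 the only nucleophilic site, so C9 never competes. The enone stores the regiochemical information (C10–C11–C12 conjugation) that a saturated ketone flanked by two methylene groups would have lost.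

Step 9
Reactants: 13 (11E)-diepoxy enone
Product: 14 (10Z)-diepoxy enol silane
Conditions: tBuMe2SiH, Pt2[(CH2=CHSiMe2)2O]3 (1 mol %), toluene, 60 °C
Reagents that add atoms: tert-butyldimethylsilane C[SiH](C)C(C)(C)C
Why: Platinum-catalysed 1,4-hydrosilylation of an enone delivers hydride to C12 and silicon to oxygen through the s-cis conformer, which should give only the C10=C11 enol silane, mainly as the Z isomer, and leaves epoxides and silyl ethers untouched.

Step 10
Reactants: 14 (10Z)-diepoxy enol silane
Product: 16 tetracyclic C15 hydroxy C10 ketone, via ketone trimethylsilyl ether 15 (not isolated)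
Conditions: TBSOTf (1.1 equiv), 2,6-di-tert-butyl-4-methylpyridine, CH2Cl2, −78 °C; aq. NaHCO3; then 1 M HCl, THF, 0 °C
Reagents that add atoms: tert-butyldimethylsilyl triflate CC(C)(C)[Si](C)(C)OS(=O)(=O)C(F)(F)F
Why: Silyl-triflate-promoted diepoxide–enol silane cascade (tandem oxa- and carbacyclisation), in which silylation of the C2–C3 epoxide, attack of the C6–C7 epoxide oxygen on C2 (oxepane A) and 6-endo anti opening of the epoxonium at tertiary C6 by C11 of the Z enol silane through a chair close rings A and B with inversion at C6, retention at C7 and an equatorial C11 side chain (also the thermodynamic, epimerisable position), after which dilute acid removes only the tertiary trimethylsilyl ether.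

Step 11
Reactants: 16 tetracyclic C15 hydroxy C10 ketone
Product: 18 bis-silyl C10/C15 diacetate, via dilithium dialkoxide 17 (not isolated)
Conditions: MeLi (4 equiv), Et2O–THF, −78 → 0 °C; then Ac2O (excess), DMAP, 0 °C → rt
Reagents that add atoms: methyllithium [Li]C; acetic anhydride CC(=O)OC(C)=O
Why: 1,2-Addition of methyllithium to the C10 ketone comes from the equatorial direction because the axial trajectory is blocked by the 1,3-diaxial C6 methyl group, which gives the axial (10R) alkoxide, and acylation of both lithium alkoxides in the same flask avoids the sluggish acetylation of hindered neutral tertiary alcohols.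

Step 12
Reactants: 18 bis-silyl C10/C15 diacetate
Product: 19 C3/C22 diol diacetate
Conditions: HF·pyridine, pyridine, THF, 0 °C → rt
Reagents that add atoms: none
Why: Fluoride-driven cleavage of the two secondary silyl ethers (Si–F bond formation) under pyridine-buffered conditions should leave the tertiary acetates and both oxepanes intact.

Step 13
Reactants: 19 C3/C22 diol diacetate
Product: 20 target CNP0325605.1
Conditions: Dess–Martin periodinane, NaHCO3, CH2Cl2, rt
Reagents that add atoms: none
Why: Dess–Martin oxidation converts both secondary alcohols into the C3 and C22 ketones under buffered neutral conditions, erases the two auxiliary stereocentres and cannot touch the fully substituted acetate carbons.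

Compound list
1 | (E)-geranylacetone, (5E)-6,10-dimethylundeca-5,9-dien-2-one | CC(=O)CC/C=C(\C)CCC=C(C)C | starting material
2 | 4-[(2S,3S)-3-{2-[(2S)-3,3-dimethyloxiran-2-yl]ethyl}-3-methyloxiran-2-yl]butan-2-one, the (3S,6S,7S)-diepoxy ketone | CC(=O)CC[C@@H]1O[C@@]1(C)CC[C@@H]1OC1(C)C | intermediate
3 | diethyl phosphonite on C11 of ketone 2 (beta-keto phosphonite) | CCOP(OCC)CC(=O)CC[C@@H]1O[C@@]1(C)CC[C@@H]1OC1(C)C | intermediate
4 | diethyl phosphonate on C11 of ketone 2 (diepoxy beta-keto phosphonate) | CCOP(=O)(OCC)CC(=O)CC[C@@H]1O[C@@]1(C)CC[C@@H]1OC1(C)C | intermediate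
5 | (2E,6E)-farnesyl acetate | CC(=O)OC/C=C(\C)CC/C=C(\C)CCC=C(C)C | starting material
6 | (2E,6S,7S,10S)-6,7:10,11-diepoxyfarnesyl acetate (18S,19S,22S in the numbering used here) | CC(=O)OC/C=C(\C)CC[C@@H]1O[C@@]1(C)CC[C@@H]1OC1(C)C | intermediate
7 | methyl (3E,7S,8S,11S)-7,8:11,12-diepoxy-4,8,12-trimethyltridec-3-enoate | COC(=O)C/C=C(\C)CC[C@@H]1O[C@@]1(C)CC[C@@H]1OC1(C)C | intermediate
8 | O-methyl lactonium triflate of lactone 9 | COC=1C[C@H]2[C@]3(C)CC[C@H](O[Si](C)(C)C(C)(C)C)C(C)(C)O[C@H]3CC[C@]2(C)[O+]=1.[O-]S(=O)(=O)C(F)(F)F | intermediate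
9 | (14S,15S,18S,19S,22S)-tricyclic lactone: rings C and D, gamma-lactone C12(=O)–O–C15 trans-fused on C14–C15, 22-OTBS | O=C1C[C@H]2[C@]3(C)CC[C@H](O[Si](C)(C)C(C)(C)C)C(C)(C)O[C@H]3CC[C@]2(C)O1 | intermediate
10 | ring C/D hydroxy Weinreb amide (C15–OH, present as its chloromagnesium alkoxide) | CON(C)C(=O)C[C@H]1[C@]2(C)CC[C@H](O[Si](C)(C)C(C)(C)C)C(C)(C)O[C@H]2CC[C@]1(C)O | intermediate
11 | ring C/D Weinreb amide, 15-OTMS, 22-OTBS | CON(C)C(=O)C[C@H]1[C@]2(C)CC[C@H](O[Si](C)(C)C(C)(C)C)C(C)(C)O[C@H]2CC[C@]1(C)O[Si](C)(C)C | intermediate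
12 | ring C/D aldehyde (C12 formyl, equatorial C13 chain on C14), 15-OTMS, 22-OTBS | O=CC[C@H]1[C@]2(C)CC[C@H](O[Si](C)(C)C(C)(C)C)C(C)(C)O[C@H]2CC[C@]1(C)O[Si](C)(C)C | intermediate
13 | (11E)-enone: C10 ketone, C11=C12, 2,3- and 6,7-epoxides, rings C and D complete | O=C(CC[C@@H]1O[C@@]1(C)CC[C@@H]1OC1(C)C)/C=C/C[C@H]1[C@]2(C)CC[C@H](O[Si](C)(C)C(C)(C)C)C(C)(C)O[C@H]2CC[C@]1(C)O[Si](C)(C)C | intermediate
14 | (10Z)-tert-butyldimethylsilyl enol ether, C10=C11 | CC(C)(C)[Si](C)(C)O/C(CC[C@@H]1O[C@@]1(C)CC[C@@H]1OC1(C)C)=C\CC[C@H]1[C@]2(C)CC[C@H](O[Si](C)(C)C(C)(C)C)C(C)(C)O[C@H]2CC[C@]1(C)O[Si](C)(C)C | intermediate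
15 | tetracyclic C10 ketone (3S,6S,7S,11S), 3-OTBS, 22-OTBS, 15-OTMS | O=C1CC[C@@H]2OC(C)(C)[C@@H](O[Si](C)(C)C(C)(C)C)CC[C@@]2(C)[C@@H]1CC[C@H]1[C@]2(C)CC[C@H](O[Si](C)(C)C(C)(C)C)C(C)(C)O[C@H]2CC[C@]1(C)O[Si](C)(C)C | intermediate
16 | tetracyclic C10 ketone with free C15–OH, 3-OTBS, 22-OTBS | O=C1CC[C@@H]2OC(C)(C)[C@@H](O[Si](C)(C)C(C)(C)C)CC[C@@]2(C)[C@@H]1CC[C@H]1[C@]2(C)CC[C@H](O[Si](C)(C)C(C)(C)C)C(C)(C)O[C@H]2CC[C@]1(C)O | intermediate
17 | dilithium (10R,15S)-dialkoxide | [Li+].[Li+].[O-][C@]1(C)CC[C@@H]2OC(C)(C)[C@@H](O[Si](C)(C)C(C)(C)C)CC[C@@]2(C)[C@@H]1CC[C@H]1[C@]2(C)CC[C@H](O[Si](C)(C)C(C)(C)C)C(C)(C)O[C@H]2CC[C@]1(C)[O-] | intermediate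
18 | (10R,15S)-diacetate, 3-OTBS, 22-OTBS | CC(=O)O[C@]1(C)CC[C@@H]2OC(C)(C)[C@@H](O[Si](C)(C)C(C)(C)C)CC[C@@]2(C)[C@@H]1CC[C@H]1[C@]2(C)CC[C@H](O[Si](C)(C)C(C)(C)C)C(C)(C)O[C@H]2CC[C@]1(C)OC(C)=O | intermediate
19 | (3S,22S)-diol (10R,15S)-diacetate | CC(=O)O[C@]1(C)CC[C@@H]2OC(C)(C)[C@@H](O)CC[C@@]2(C)[C@@H]1CC[C@H]1[C@]2(C)CC[C@H](O)C(C)(C)O[C@H]2CC[C@]1(C)OC(C)=O | intermediate
20 | CNP0325605.1, (6S,7S,10R,11S,14S,15S,18S,19S)-3,22-dioxo 10,15-diacetate | CC(=O)O[C@]1(C)CC[C@@H]2OC(C)(C)C(=O)CC[C@@]2(C)[C@@H]1CC[C@H]1[C@]2(C)CCC(=O)C(C)(C)O[C@H]2CC[C@]1(C)OC(C)=O | target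

Total step count: 13. Longest linear sequence: 11 steps (5 to 20, steps 3 to 13).

Steps most likely to fail

Step 10. The internal epoxide may be activated before the terminal one. The hindered trisubstituted enol silane may lose its silyl group by protonation, or the epoxonium ion may be intercepted by other Lewis basic oxygens of the large substrate. The fallback folds rings A and B on the small fragment before the union. It sets out from 4. Soft enolisation (TBSOTf, Et3N, CH2Cl2) gives phosphonate enol silane F1. The same silyl triflate cascade (TBSOTf, 2,6-di-tert-butyl-4-methylpyridine, −78 °C) gives bicyclic beta-keto phosphonate F2, with the phosphonate equatorial on C11. Horner–Wadsworth–Emmons reaction of its sodium salt (NaH, THF, reflux) with aldehyde 12 gives exocyclic enone F3. Hydrogenation (H2, Pd/C, EtOAc) from the face opposite the axial C6 methyl group comes back to the route at 15.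

Step 5. The C15 cation may lose a proton, or the cascade may stall after oxepane formation, because an ester carbonyl is a weak terminating nucleophile. The fallback uses a hydroxyl terminator and restores the oxidation level afterwards. It sets out from 7. Reduction with iBu2AlH (CH2Cl2, −78 °C) gives diepoxy homofarnesol F4. The silyl triflate cascade then ends by capture of C15 by the primary alcohol and gives tricyclic tetrahydrofuran F5. Ether-to-lactone oxidation of the C12 methylene (RuCl3 cat., NaIO4, CCl4–MeCN–H2O) comes back to the route at 9.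

Step 11. The hindered ketone may be enolised instead of attacked, facial selectivity may erode, or acylation of the axial alkoxide may be incomplete and accompanied by elimination. The fallback builds the carbinol through an epoxide. It sets out from 16. Corey–Chaykovsky reaction with dimethylsulfonium methylide (Me3SI, n-BuLi, THF) attacks equatorially for the same steric reason and gives spiro-epoxide F6. LiEt3BH opens it at the methylene carbon to bis-silyl diol F7. Lewis acid catalysed acetylation (Ac2O, Sc(OTf)3 cat., MeCN, −20 °C) comes back to the route at 18.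

Further compounds
F1 | step 10 | phosphonate enol silane (tert-butyldimethylsilyl enol ether of 4, C10=C11) | CCOP(=O)(OCC)C=C(O[Si](C)(C)C(C)(C)C)CC[C@@H]1O[C@@]1(C)CC[C@@H]1OC1(C)C
F2 | step 10 | bicyclic beta-keto phosphonate (rings A and B, C10 ketone, equatorial C11 phosphonate, 3-OTBS) | O=C1CC[C@@H]2OC(C)(C)[C@@H](O[Si](C)(C)C(C)(C)C)CC[C@@]2(C)[C@@H]1P(=O)(OCC)OCC
F3 | step 10 | exocyclic enone (C11=C12, alkene geometry left open) | O=C1CC[C@@H]2OC(C)(C)[C@@H](O[Si](C)(C)C(C)(C)C)CC[C@@]2(C)C1=CC[C@H]1[C@]2(C)CC[C@H](O[Si](C)(C)C(C)(C)C)C(C)(C)O[C@H]2CC[C@]1(C)O[Si](C)(C)C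
F4 | step 5 | diepoxy homofarnesol | OCC/C=C(\C)CC[C@@H]1O[C@@]1(C)CC[C@@H]1OC1(C)C
F5 | step 5 | tricyclic tetrahydrofuran (C12–O–C15 ether, 22-OTBS) | C1C[C@H]2[C@]3(C)CC[C@H](O[Si](C)(C)C(C)(C)C)C(C)(C)O[C@H]3CC[C@]2(C)O1
F6 | step 11 | spiro-epoxide at C10 (axial oxygen) | O1C[C@]12CC[C@@H]3OC(C)(C)[C@@H](O[Si](C)(C)C(C)(C)C)CC[C@@]3(C)[C@@H]2CC[C@H]1[C@]2(C)CC[C@H](O[Si](C)(C)C(C)(C)C)C(C)(C)O[C@H]2CC[C@]1(C)O
F7 | step 11 | bis-silyl (10R,15S)-diol | O[C@]1(C)CC[C@@H]2OC(C)(C)[C@@H](O[Si](C)(C)C(C)(C)C)CC[C@@]2(C)[C@@H]1CC[C@H]1[C@]2(C)CC[C@H](O[Si](C)(C)C(C)(C)C)C(C)(C)O[C@H]2CC[C@]1(C)O
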